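Both pyrrole–quinoline bonds are kept intact and the two quinoline benzo rings are opened instead. Each quinoline C5, which carries pyrrole C3 or C4 and sits beside the oxygenated C6 and C7, is traced back to the carbonyl carbon of a diaryl ketone, and C8 to the methyl carbon of a 2-methylpyridine. In one operation, twofold lateral metalation, acylation with methyl methoxyacetate (C7–C8) and aldol cyclodehydration (C5–C6) close both carbocycles as 6-methoxyquinolin-7-ols, with the hindered biaryl bonds already in place. The precursor is the pyrrole-3,4-diyl bis(2-methylpyridin-3-yl ketone) that already bears the complete (S)-3-methylazecanylpropyl chain on nitrogen.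

Key step: step 10

Remark on stereochemistry: an (R)-configured 3-hydroxy-2-methylpropanoate unit gives the (S)-azecane only if its hydroxymethyl carbon becomes the N-bound C2 and its carboxyl carbon becomes C4; a lactam closed on the carboxyl carbon would give the (R)-amine. The route therefore starts from (R)-3-bromo-2-methylpropan-1-ol, the same C3 unit with the former carboxyl carbon as CH2Br, and closes the ten-membered ring by sulfonamide N-alkylation instead of medium-ring lactamization. The stereocentre is never adjacent to a carbonyl group.

Assumption: the target is listed as the neutral free base; it would be handled under argon because the catechol units oxidise in air.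

Step 1
Reactants: 1 (R)-3-bromo-2-methylpropan-1-ol; 2 (6-bromohexyloxy)(tert-butyl)dimethylsilane
Product: 4 (S)-9-[(tert-butyldimethylsilyl)oxy]-2-methylnonan-1-ol, via [6-(tert-butyldimethylsilyloxy)hexyl]magnesium bromide 3 (not isolated)
Conditions: 2, Mg, THF, 45 °C; then 1 (3 in 2.5 equiv), Li2CuCl4 (5 mol %), THF–NMP, −20 °C to rt
Reagents that add atoms: none
Why: Copper-catalysed Grignard cross-coupling at a primary alkyl bromide (Kochi coupling), in which the first equivalent of 3 turns the hydroxyl group of 1 into its magnesium alkoxide and the second displaces bromide, while the stereocentre, one carbon away from the reacting centre, is carried over unchanged from 1 (the descriptor changes from R to S only through the priority rules).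

Step 2
Reactants: 4 (S)-9-[(tert-butyldimethylsilyl)oxy]-2-methylnonan-1-ol; 5 tert-butyl [(2-nitrophenyl)sulfonyl]carbamate
Product: 6 tert-butyl {(2S)-9-[(tert-butyldimethylsilyl)oxy]-2-methylnonyl}[(2-nitrophenyl)sulfonyl]carbamate
Conditions: PPh3, DIAD, THF, 0 °C to rt
Reagents that add atoms: none
Why: Fukuyama–Mitsunobu N-alkylation, in which the acidic N–H of the Boc-activated sulfonamide protonates the betaine and the resulting anion displaces the activated primary oxygen, so that monoalkylation is the only outcome and the neighbouring stereocentre is not touched.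

Step 3
Reactants: 6 tert-butyl {(2S)-9-[(tert-butyldimethylsilyl)oxy]-2-methylnonyl}[(2-nitrophenyl)sulfonyl]carbamate
Product: 7 N-[(2S)-9-hydroxy-2-methylnonyl]-2-nitrobenzenesulfonamide
Conditions: HCl (4 M in 1,4-dioxane), MeOH, rt
Reagents that add atoms: none
Why: Acidolysis, in which HCl cleaves the tert-butyl carbamate with loss of isobutene and CO2 and catalyses methanolysis of the primary silyl ether in the same flask, while the sulfonamide and the stereocentre are inert to acid.

Step 4
Reactants: 7 N-[(2S)-9-hydroxy-2-methylnonyl]-2-nitrobenzenesulfonamide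
Product: 8 (3S)-3-methyl-1-[(2-nitrophenyl)sulfonyl]azecane
Conditions: PPh3, DIAD, toluene–THF, slow addition of 7 (final 0.005 M), rt
Reagents that add atoms: none
Why: Intramolecular Fukuyama–Mitsunobu alkylation (10-exo-tet at the unbranched primary carbon, forming N1–C10), a known way to eight- to ten-membered cyclic sulfonamides, in which high dilution favours ring closure over oligomerisation and no stereocentre is formed or touched.

Step 5
Reactants: 8 (3S)-3-methyl-1-[(2-nitrophenyl)sulfonyl]azecane
Product: 9 (S)-3-methylazecane
Conditions: PhSH, K2CO3, DMF, rt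
Reagents that add atoms: none
Why: Fukuyama deprotection, in which thiolate adds to the nitroarene (nucleophilic aromatic substitution through a Meisenheimer complex) and the sulfonamide collapses with loss of SO2 to free the secondary amine without affecting the stereocentre.

Step 6
Reactants: 10 dimethyl 1H-pyrrole-3,4-dicarboxylate; 11 1-bromo-3-chloropropane
Product: 12 dimethyl 1-(3-chloropropyl)-1H-pyrrole-3,4-dicarboxylate
Conditions: 11 (3 equiv), K2CO3, DMF, rt
Reagents that add atoms: none
Why: SN2 N-alkylation of the pyrrolide anion (the two ester groups make the N–H acidic enough for K2CO3), which displaces bromide much faster than chloride and so leaves the chloride end of the chain intact.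

Step 7
Reactants: 12 dimethyl 1-(3-chloropropyl)-1H-pyrrole-3,4-dicarboxylate
Product: 13 1-(3-chloropropyl)-N3,N4-dimethoxy-N3,N4-dimethyl-1H-pyrrole-3,4-dicarboxamide
Conditions: MeNH(OMe)·HCl (4 equiv), iPrMgCl (8 equiv), THF, −20 to 0 °C
Reagents that add atoms: N,O-dimethylhydroxylamine hydrochloride, Cl.CNOC
Why: Direct ester aminolysis by the chloromagnesium amide of N,O-dimethylhydroxylamine (Weinreb amide synthesis), a nucleophile strong enough for the pyrrole-conjugated esters at low temperature and unreactive towards the primary alkyl chloride.

Step 8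
Reactants: 13 1-(3-chloropropyl)-N3,N4-dimethoxy-N3,N4-dimethyl-1H-pyrrole-3,4-dicarboxamide; 14 3-bromo-2-methylpyridine
Product: 16 [1-(3-chloropropyl)-1H-pyrrole-3,4-diyl]bis[(2-methylpyridin-3-yl)methanone], via (2-methylpyridin-3-yl)magnesium chloride 15 (not isolated)
Conditions: 14 (3.3 equiv), iPrMgCl·LiCl (3.0 equiv), THF, 0 °C to rt; then 13, 0 °C to rt; aq NH4Cl
Reagents that add atoms: none
Why: Bromine–magnesium exchange followed by Weinreb ketone synthesis, in which each amide gives a chelated tetrahedral magnesium adduct that survives until the quench, so both ketones form without over-addition, and the aryl Grignard reagent neither displaces the primary chloride nor deprotonates the 2-methyl groups.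

Step 9
Reactants: 16 [1-(3-chloropropyl)-1H-pyrrole-3,4-diyl]bis[(2-methylpyridin-3-yl)methanone]; 9 (S)-3-methylazecane
Product: 17 [1-{3-[(3S)-3-methylazecan-1-yl]propyl}-1H-pyrrole-3,4-diyl]bis[(2-methylpyridin-3-yl)methanone]
Conditions: 9 (1.3 equiv), NaI (0.2 equiv), K2CO3, MeCN, 80 °C
Reagents that add atoms: none
Why: SN2 N-alkylation of the secondary amine by the primary chloride with in situ Finkelstein activation by iodide, in which the hindered, weakly nucleophilic pyridine nitrogens and the non-enolisable ketones do not interfere and the stereocentre of 9 is remote from the reacting nitrogen.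

Step 10
Reactants: 17 [1-{3-[(3S)-3-methylazecan-1-yl]propyl}-1H-pyrrole-3,4-diyl]bis[(2-methylpyridin-3-yl)methanone]; 18 methyl methoxyacetate
Product: 20 5,5'-[1-{3-[(3S)-3-methylazecan-1-yl]propyl}-1H-pyrrole-3,4-diyl]bis(6-methoxyquinolin-7-ol), via bis(3-methoxy-2-oxopropyl) diketone 19 (not isolated)
Conditions: lithium 2,2,6,6-tetramethylpiperidide (LiTMP, from n-BuLi and 2,2,6,6-tetramethylpiperidine, 4.5 equiv), THF, −78 °C; 18 (4 equiv), −78 to 0 °C; then MeOH (LiOMe formed in situ), 65 °C; aq NH4Cl
Reagents that add atoms: none
Why: LiTMP, which has no β-hydrogen and so cannot reduce the diaryl ketones, removes one proton from each 2-methyl group (acidified by the ring nitrogen and the ortho acyl group) to give a bis(aza-dienolate) in which both ketones are masked, and each picolyl carbon is then C-acylated by 18 in a Claisen-type condensation (C7–C8), the new pyridylmethyl ketone taking up the second equivalent of base per arm, to give 19 as its bis(enolate). Methanol turns the lithium bases into LiOMe, under which the two α-positions of each new ketone equilibrate; the enolate at the methoxy-bearing carbon adds to the non-enolisable pyrrolyl pyridyl ketone (C5–C6), the carbinol next to the electron-rich pyrrole loses water easily, and tautomerisation gives the 7-hydroxy-6-methoxy benzo ring. The closest known reaction types are the lateral metalation–acylation of 2-methylpyridines and ortho-methylaryl ketones and the base-mediated aldol cyclodehydration of 2-(2-oxoalkyl)aryl ketones to 2-naphthols. Each of the two rings closes by a 6-(enolendo)-exo-trig aldol addition followed by dehydration, and no stereocentre is formed. The step needs site selectivity between C6 and the more acidic C8 of each arm and chemoselectivity against condensation between the arms: C8 cannot reach the ketone of its own arm, its addition to the ketone of the other arm would have to build a fully substituted carbinol in a seven-membered ring and is reversible, whereas closure through C6 is removed from every equilibrium by aromatisation. The oxygen pattern is fixed by connectivity, because the ketone carbon becomes C5, the methoxymethylene carbon C6 and the ester carbonyl carbon C7.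

Step 11
Reactants: 20 5,5'-[1-{3-[(3S)-3-methylazecan-1-yl]propyl}-1H-pyrrole-3,4-diyl]bis(6-methoxyquinolin-7-ol)
Product: 21 5,5'-[1-{3-[(3S)-3-methylazecan-1-yl]propyl}-1H-pyrrole-3,4-diyl]bis(quinoline-6,7-diol)
Conditions: BBr3 (12 equiv), CH2Cl2, −78 °C to rt, argon; MeOH quench, evaporation; degassed aq NaHCO3
Reagents that add atoms: none
Why: Lewis acid-mediated aryl methyl ether cleavage, in which BBr3 (in excess, because three basic nitrogens and two phenols bind it first) coordinates each methoxy oxygen and bromide removes the methyl group by SN2, a standard demethylation of polyphenolic aryl pyrroles that does not affect the stereocentre.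

Compound list
1 | (R)-3-bromo-2-methylpropan-1-ol | C[C@H](CO)CBr | starting material
2 | (6-bromohexyloxy)(tert-butyl)dimethylsilane | BrCCCCCCO[Si](C)(C)C(C)(C)C | starting material
3 | [6-(tert-butyldimethylsilyloxy)hexyl]magnesium bromide | Br[Mg]CCCCCCO[Si](C)(C)C(C)(C)C | intermediate (not isolated)
4 | (S)-9-[(tert-butyldimethylsilyl)oxy]-2-methylnonan-1-ol | C[C@H](CO)CCCCCCCO[Si](C)(C)C(C)(C)C | intermediate
5 | tert-butyl [(2-nitrophenyl)sulfonyl]carbamate | CC(C)(C)OC(=O)NS(=O)(=O)c1ccccc1[N+](=O)[O-] | starting material
6 | tert-butyl {(2S)-9-[(tert-butyldimethylsilyl)oxy]-2-methylnonyl}[(2-nitrophenyl)sulfonyl]carbamate | C[C@H](CN(C(=O)OC(C)(C)C)S(=O)(=O)c1ccccc1[N+](=O)[O-])CCCCCCCO[Si](C)(C)C(C)(C)C | intermediate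
7 | N-[(2S)-9-hydroxy-2-methylnonyl]-2-nitrobenzenesulfonamide | C[C@H](CNS(=O)(=O)c1ccccc1[N+](=O)[O-])CCCCCCCO | intermediate
8 | (3S)-3-methyl-1-[(2-nitrophenyl)sulfonyl]azecane | C[C@H]1CCCCCCCN(S(=O)(=O)c2ccccc2[N+](=O)[O-])C1 | intermediate
9 | (S)-3-methylazecane | C[C@H]1CCCCCCCNC1 | intermediate
10 | dimethyl 1H-pyrrole-3,4-dicarboxylate | COC(=O)c1c[nH]cc1C(=O)OC | starting material
11 | 1-bromo-3-chloropropane | ClCCCBr | starting material
12 | dimethyl 1-(3-chloropropyl)-1H-pyrrole-3,4-dicarboxylate | COC(=O)c1cn(CCCCl)cc1C(=O)OC | intermediate
13 | 1-(3-chloropropyl)-N3,N4-dimethoxy-N3,N4-dimethyl-1H-pyrrole-3,4-dicarboxamide | CON(C)C(=O)c1cn(CCCCl)cc1C(=O)N(C)OC | intermediate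
14 | 3-bromo-2-methylpyridine | Cc1ncccc1Br | starting material
15 | (2-methylpyridin-3-yl)magnesium chloride | Cc1ncccc1[Mg]Cl | intermediate (not isolated)
16 | [1-(3-chloropropyl)-1H-pyrrole-3,4-diyl]bis[(2-methylpyridin-3-yl)methanone] | Cc1ncccc1C(=O)c1cn(CCCCl)cc1C(=O)c1cccnc1C | intermediate
17 | [1-{3-[(3S)-3-methylazecan-1-yl]propyl}-1H-pyrrole-3,4-diyl]bis[(2-methylpyridin-3-yl)methanone] | C[C@H]1CCCCCCCN(CCCn2cc(C(=O)c3cccnc3C)c(C(=O)c3cccnc3C)c2)C1 | intermediate
18 | methyl methoxyacetate | COCC(=O)OC | starting material
19 | 1,1'-{[1-{3-[(3S)-3-methylazecan-1-yl]propyl}-1H-pyrrole-3,4-diyl]bis(carbonylpyridine-3,2-diyl)}bis(3-methoxypropan-2-one) | C[C@H]1CCCCCCCN(CCCn2cc(C(=O)c3cccnc3CC(=O)COC)c(C(=O)c3cccnc3CC(=O)COC)c2)C1 | intermediate (not isolated)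
20 | 5,5'-[1-{3-[(3S)-3-methylazecan-1-yl]propyl}-1H-pyrrole-3,4-diyl]bis(6-methoxyquinolin-7-ol) | C[C@H]1CCCCCCCN(CCCn2cc(-c3c(OC)c(O)cc4ncccc34)c(-c3c(OC)c(O)cc4ncccc34)c2)C1 | intermediate
21 | 5,5'-[1-{3-[(3S)-3-methylazecan-1-yl]propyl}-1H-pyrrole-3,4-diyl]bis(quinoline-6,7-diol) | C[C@H]1CCCCCCCN(CCCn2cc(-c3c(O)c(O)cc4ncccc34)c(-c3c(O)c(O)cc4ncccc34)c2)C1 | target

Total step count: 11

Longest linear sequence: 8 steps (steps 1, 2, 3, 4, 5, 9, 10, 11)

Steps most likely to fail

Step 10. Acylation may stay incomplete because the ester is lost to enolisation and self-condensation. Ring closure may stall because the C6 enolate is thinly populated and the pyrrole-conjugated ketone is a weak acceptor. The C8 enolate of one arm may condense with the ketone of the other arm, and methoxide may cleave the new ketone by retro-Claisen reaction. The fallback sets out from 17 and comes back at 20, passing through 19 as an isolated compound; it makes no compound outside the compound list (F0). The cascade is split into two operations, and the ring-closing nucleophile is defined by base stoichiometry instead of by alkoxide equilibration. Lateral lithiation of 17 with LiTMP (2.2 equiv) and acylation with 2-methoxy-N-methoxy-N-methylacetamide would give 19 after work-up, because the chelated tetrahedral adducts persist in the flask and no enolate chemistry can follow. Isolated 19 would then be treated with an excess of LiTMP in THF (or KNH2 in liquid NH3) to form the α,α′-dianion of each methoxyacetonyl ketone. As with the 1,3-dianions of benzyl ketones, the last-formed and least stabilised carbanion (C6) is the one that adds to a ketone, so each arm would close onto its own C5 carbonyl while C8 stays tied up as the enolate. Acidic work-up (AcOH, 60 °C) would dehydrate and aromatise the aldolates to 20.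

Step 4. Intermolecular alkylation to dimers and oligomers may outrun the ten-membered ring closure, which is slowed by transannular strain. The fallback sets out from 1 and comes back at 8; the ring is closed at a C=C bond instead of at nitrogen. Copper-catalysed coupling of 1 with but-3-en-1-ylmagnesium bromide (Li2CuCl4, THF) would give (S)-2-methylhept-6-en-1-ol F1. N-(But-3-en-1-yl)-2-nitrobenzenesulfonamide F2, made from but-3-en-1-amine and 2-nitrobenzenesulfonyl chloride, would be alkylated with F1 under Mitsunobu conditions to give the diene N-(but-3-en-1-yl)-N-[(2S)-2-methylhept-6-en-1-yl]-2-nitrobenzenesulfonamide F3. Ring-closing metathesis with the second-generation Grubbs catalyst in dilute CH2Cl2 at reflux would give (3S)-3-methyl-1-[(2-nitrophenyl)sulfonyl]-1,2,3,4,5,6,9,10-octahydroazecine F4 as a mixture of alkene isomers. Diimide (TsNHNH2, NaOAc, aqueous DME, reflux) would saturate the C7=C8 bond without touching the nitro group and give 8.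

Step 8. The second acyl substitution may stall next to the first bulky magnesium chelate on an amide that the pyrrole nitrogen deactivates, or the first tetrahedral alkoxide may be captured by the neighbouring amide, so that keto amide or lactol-type material accumulates. The fallback sets out from 14 (through its Grignard reagent 15) and comes back at 16; the two ketones are made on a fumarate and the pyrrole ring is built afterwards. Fumaryl chloride and N,O-dimethylhydroxylamine hydrochloride (pyridine, CH2Cl2) would give (2E)-N1,N4-dimethoxy-N1,N4-dimethylbut-2-enediamide F5. Addition of 15 to both amide groups would give (2E)-1,4-bis(2-methylpyridin-3-yl)but-2-ene-1,4-dione F6. Van Leusen pyrrole synthesis with TosMIC and NaH in THF–DMSO would build the ring across the enedione double bond and give (1H-pyrrole-3,4-diyl)bis[(2-methylpyridin-3-yl)methanone] F7. N-Alkylation of F7 with 11 (K2CO3, DMF) would give 16.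

Further compounds
F0 | step 10 | none | none
F1 | step 4 | (S)-2-methylhept-6-en-1-ol | C[C@H](CO)CCCC=C
F2 | step 4 | N-(but-3-en-1-yl)-2-nitrobenzenesulfonamide | C=CCCNS(=O)(=O)c1ccccc1[N+](=O)[O-]
F3 | step 4 | N-(but-3-en-1-yl)-N-[(2S)-2-methylhept-6-en-1-yl]-2-nitrobenzenesulfonamide | C[C@H](CN(CCC=C)S(=O)(=O)c1ccccc1[N+](=O)[O-])CCCC=C
F4 | step 4 | (3S)-3-methyl-1-[(2-nitrophenyl)sulfonyl]-1,2,3,4,5,6,9,10-octahydroazecine (mixture of alkene isomers) | C[C@H]1CCCC=CCCN(S(=O)(=O)c2ccccc2[N+](=O)[O-])C1
F5 | step 8 | (2E)-N1,N4-dimethoxy-N1,N4-dimethylbut-2-enediamide | CON(C)C(=O)/C=C/C(=O)N(C)OC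
F6 | step 8 | (2E)-1,4-bis(2-methylpyridin-3-yl)but-2-ene-1,4-dione | Cc1ncccc1C(=O)/C=C/C(=O)c1cccnc1C
F7 | step 8 | (1H-pyrrole-3,4-diyl)bis[(2-methylpyridin-3-yl)methanone] | Cc1ncccc1C(=O)c1c[nH]cc1C(=O)c1cccnc1C
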